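**Retrosynthetic overview**

- Feature: in the 2H-chromene, C4a and C8a are neighbouring benzene carbons that carry C4 and O1, so the pyran ring (O1–C2–C3–C4) is one molecule of 3-methylbut-2-enal laid across a C4a≡C8a aryne. That aryne has the same indolyl group at C5 and C8 and the same methoxy group at C6 and C7, so the direction of addition is immaterial.
- Kumbicin C ⇐ N-desulfonylation of chromenol 18 ⇐ removal of the C6 methyl group through the C6/C8a para-quinone (only the C6 oxygen is para to O1) ⇐ 6,7-dimethoxychromene 15.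
- 15 ⇐ aryne 12 + enal 11 (bonds C8a–O1 and C4a–C4, then O1–C2) ⇐ silyl triflate 10.
- 10 ⇐ retro-Brook shift and triflation of bromophenol 6 ⇐ phenol 5 ⇐ double Suzuki coupling of dibromophenol 3 with boronic acid 4 ⇐ dibromide 1.
- Ring order: the benzene core and both indoles are bought; the pyran ring is the only ring made (step 6), and it is opened and closed again once (steps 7 and 8).

Key step: step 6

Remark: the target has no stereocentre, so no stereocontrol is needed; 1, 4 and 11 are taken as catalogue compounds.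

**Route**

Step 1
Reactants: 1 1,4-dibromo-2,3-dimethoxybenzene
Product: 3 2,5-dibromo-3,4-dimethoxyphenol, via lithium aryltriisopropoxyborate 2 (not isolated)
Conditions: LiN(iPr)2 (1.2 equiv) added to 1 and B(OiPr)3 (1.5 equiv), THF, −78 °C; then AcOH, 30% H2O2, 0 °C → rt
Reagents that add atoms: hydrogen peroxide, OO
Why: Bromine-directed ortho-lithiation at the only kind of ring C–H, with the borate present as an in situ trap so that LiBr loss and halogen migration are outrun, followed by peroxide oxidation of the C–B bond, should give the phenol (directed metalation, borylation and oxidation).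

Step 2
Reactants: 3 2,5-dibromo-3,4-dimethoxyphenol; 4 1-(phenylsulfonyl)indol-3-ylboronic acid (2.6 equiv)
Product: 5 3,4-dimethoxy-2,5-bis[1-(phenylsulfonyl)indol-3-yl]phenol
Conditions: Pd(OAc)2 (5 mol %), 2-dicyclohexylphosphino-2',6'-dimethoxybiphenyl (10 mol %), K3PO4 (5 equiv), dioxane/H2O 5:1, degassed, 80 °C
Reagents that add atoms: none
Why: A double Suzuki–Miyaura coupling with a zerovalent palladium/biarylphosphine catalyst should tolerate the ortho-substituted, electron-rich bromides and the free phenol, and the sulfonyl group keeps the indolylboronic acid stable enough to couple twice.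

Step 3
Reactants: 5 3,4-dimethoxy-2,5-bis[1-(phenylsulfonyl)indol-3-yl]phenol
Product: 6 2-bromo-4,5-dimethoxy-3,6-bis[1-(phenylsulfonyl)indol-3-yl]phenol
Conditions: NBS (1.0 equiv), dry CH2Cl2, −20 → 0 °C
Reagents that add atoms: N-bromosuccinimide, O=C1CCC(=O)N1Br
Why: Electrophilic aromatic bromination should go to the single free position of the central ring, which is ortho to the hydroxyl and para to a methoxy group, while the sulfonyl-deactivated indoles stay untouched.

Step 4
Reactants: 6 2-bromo-4,5-dimethoxy-3,6-bis[1-(phenylsulfonyl)indol-3-yl]phenol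
Product: 7 {2-bromo-4,5-dimethoxy-3,6-bis[1-(phenylsulfonyl)indol-3-yl]phenoxy}trimethylsilane
Conditions: (Me3Si)2NH, THF, 65 °C; volatiles removed, used crude
Reagents that add atoms: hexamethyldisilazane, C[Si](C)(C)N[Si](C)(C)C
Why: O-Silylation of a phenol with a silazane needs no base or salt work-up and should deliver the moisture-sensitive aryl silyl ether ready for the next step.

Step 5
Reactants: 7 {2-bromo-4,5-dimethoxy-3,6-bis[1-(phenylsulfonyl)indol-3-yl]phenoxy}trimethylsilane
Product: 10 3,4-dimethoxy-2,5-bis[1-(phenylsulfonyl)indol-3-yl]-6-(trimethylsilyl)phenyl trifluoromethanesulfonate, via aryllithium 8 (not isolated), via lithium phenoxide 9 (not isolated)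
Conditions: n-BuLi (1.1 equiv), THF, −100 → −78 °C; then Tf2O (1.2 equiv), −78 → 0 °C
Reagents that add atoms: trifluoromethanesulfonic anhydride, O=S(=O)(OS(=O)(=O)C(F)(F)F)C(F)(F)F
Why: Bromine–lithium exchange at −100 °C should be faster than deprotonation at indole C2, the ortho-lithio silyl ether then undergoes the 1,3 O→C silyl shift (retro-Brook rearrangement), and the phenoxide is triflated in the same flask.

Step 6
Reactants: 10 3,4-dimethoxy-2,5-bis[1-(phenylsulfonyl)indol-3-yl]-6-(trimethylsilyl)phenyl trifluoromethanesulfonate; 11 3-methylbut-2-enal (5 equiv)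
Product: 15 6,7-dimethoxy-2,2-dimethyl-5,8-bis[1-(phenylsulfonyl)indol-3-yl]-2H-chromene, via aryne 12 (not isolated), via benzoxete 13 (not isolated), via ortho-quinone methide 14 (not isolated)
Conditions: CsF (4 equiv), MeCN, 23 → 50 °C
Reagents that add atoms: none
Why: Fluoride attack on silicon with loss of triflate (Kobayashi 1,2-elimination) gives aryne 12, whose strained C4a≡C8a bond adds across the C=O of 11 in a formal [2+2] (carbonyl oxygen onto one aryne carbon, the resulting aryl anion onto the carbonyl carbon; four-membered closure) to give benzoxete 13. Conrotatory 4π ring opening of 13 gives ortho-quinone methide 14, and a thermal disrotatory oxa-6π electrocyclisation of its O=C8a–C4a=C4–C3=C2 triene closes the pyran ring at O1–C2. The closest known reaction type is the fluoride-induced insertion of arynes into the carbonyl group of α,β-unsaturated aldehydes, which gives 2H-chromenes. No stereocentre remains, because the stereogenic benzoxete carbon becomes sp2 in 14 and C2 carries two methyl groups. Regiochemistry is not an issue, because 12 has a mirror plane through the midpoint of the aryne bond and both orientations of the aldehyde lead to 15. The step needs a 1:1 coupling and a ring closure that outruns capture of 14 by a second aryne or aldehyde: the dimethylvinyl arm makes the 6π closure intramolecular, the C5 indolyl group pushes that arm to the carbonyl side, and sparingly soluble CsF keeps the aryne concentration low.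

Step 7
Reactants: 15 6,7-dimethoxy-2,2-dimethyl-5,8-bis[1-(phenylsulfonyl)indol-3-yl]-2H-chromene
Product: 16 2-[(1Z)-3-hydroxy-3-methylbut-1-en-1-yl]-5-methoxy-3,6-bis[1-(phenylsulfonyl)indol-3-yl]-1,4-benzoquinone
Conditions: (NH4)2Ce(NO3)6 (2.3 equiv), MeCN/H2O 3:1, 0 °C, short reaction time
Reagents that add atoms: water, O
Why: Oxidative dealkylation of a hydroquinone diether by tetravalent cerium should single out the C6/C8a para pair, because water adds at these two carbons and the products leave as methanol and as the tertiary allylic oxygen, which stays on C2 as the alcohol, while the sulfonyl groups shield the indoles.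

Step 8
Reactants: 16 2-[(1Z)-3-hydroxy-3-methylbut-1-en-1-yl]-5-methoxy-3,6-bis[1-(phenylsulfonyl)indol-3-yl]-1,4-benzoquinone
Product: 18 7-methoxy-2,2-dimethyl-5,8-bis[1-(phenylsulfonyl)indol-3-yl]-2H-chromen-6-ol, via hydroquinone 17 (not isolated)
Conditions: Na2S2O4, THF/H2O, 23 °C, argon; organic phase dried, then p-TsOH·H2O (5 mol %), CH2Cl2, 23 °C
Reagents that add atoms: none
Why: Dithionite reduction of the quinone followed by acid-catalysed cyclodehydration of the (Z)-2-(3-hydroxy-3-methylbutenyl)phenol should close the chromene again, because only the C8a hydroxyl can reach the allylic cation in a six-membered ring and the C6 hydroxyl is left free.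

Step 9
Reactants: 18 7-methoxy-2,2-dimethyl-5,8-bis[1-(phenylsulfonyl)indol-3-yl]-2H-chromen-6-ol
Product: 19 Kumbicin C, 5,8-di(1H-indol-3-yl)-7-methoxy-2,2-dimethyl-2H-chromen-6-ol
Conditions: Bu4NF (1 M in THF, 6 equiv), THF, 65 °C, argon; aqueous work-up
Reagents that add atoms: none
Why: Fluoride attacks the sulfonyl sulfur and expels the indolide (N-desulfonylation), a method that neither alkylates the phenol nor reduces the chromene double bond.

**Compound list**

1 | 1,4-dibromo-2,3-dimethoxybenzene | COc1c(Br)ccc(Br)c1OC | starting material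
2 | lithium (2,5-dibromo-3,4-dimethoxyphenyl)triisopropoxyborate | COc1c(Br)cc([B-](OC(C)C)(OC(C)C)OC(C)C)c(Br)c1OC.[Li+] | intermediate (not isolated)
3 | 2,5-dibromo-3,4-dimethoxyphenol | COc1c(Br)cc(O)c(Br)c1OC | intermediate
4 | 1-(phenylsulfonyl)indol-3-ylboronic acid | OB(O)c1cn(S(=O)(=O)c2ccccc2)c2ccccc12 | starting material
5 | 3,4-dimethoxy-2,5-bis[1-(phenylsulfonyl)indol-3-yl]phenol | COc1c(OC)c(-c2cn(S(=O)(=O)c3ccccc3)c3ccccc23)c(O)cc1-c1cn(S(=O)(=O)c2ccccc2)c2ccccc12 | intermediate
6 | 2-bromo-4,5-dimethoxy-3,6-bis[1-(phenylsulfonyl)indol-3-yl]phenol | COc1c(OC)c(-c2cn(S(=O)(=O)c3ccccc3)c3ccccc23)c(O)c(Br)c1-c1cn(S(=O)(=O)c2ccccc2)c2ccccc12 | intermediate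
7 | {2-bromo-4,5-dimethoxy-3,6-bis[1-(phenylsulfonyl)indol-3-yl]phenoxy}trimethylsilane | COc1c(OC)c(-c2cn(S(=O)(=O)c3ccccc3)c3ccccc23)c(O[Si](C)(C)C)c(Br)c1-c1cn(S(=O)(=O)c2ccccc2)c2ccccc12 | intermediate
8 | {3,4-dimethoxy-2,5-bis[1-(phenylsulfonyl)indol-3-yl]-6-(trimethylsilyloxy)phenyl}lithium | COc1c(OC)c(-c2cn(S(=O)(=O)c3ccccc3)c3ccccc23)c(O[Si](C)(C)C)c([Li])c1-c1cn(S(=O)(=O)c2ccccc2)c2ccccc12 | intermediate (not isolated)
9 | lithium 3,4-dimethoxy-2,5-bis[1-(phenylsulfonyl)indol-3-yl]-6-(trimethylsilyl)phenoxide | COc1c(OC)c(-c2cn(S(=O)(=O)c3ccccc3)c3ccccc23)c([O-])c([Si](C)(C)C)c1-c1cn(S(=O)(=O)c2ccccc2)c2ccccc12.[Li+] | intermediate (not isolated)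
10 | 3,4-dimethoxy-2,5-bis[1-(phenylsulfonyl)indol-3-yl]-6-(trimethylsilyl)phenyl trifluoromethanesulfonate | COc1c(OC)c(-c2cn(S(=O)(=O)c3ccccc3)c3ccccc23)c(OS(=O)(=O)C(F)(F)F)c([Si](C)(C)C)c1-c1cn(S(=O)(=O)c2ccccc2)c2ccccc12 | intermediate
11 | 3-methylbut-2-enal | CC(C)=CC=O | starting material
12 | 4,5-dimethoxy-3,6-bis[1-(phenylsulfonyl)indol-3-yl]benzyne | COC1=C(c2cn(S(=O)(=O)c3ccccc3)c3ccccc23)C#CC(c2cn(S(=O)(=O)c3ccccc3)c3ccccc23)=C1OC | intermediate (not isolated)
13 | 4,5-dimethoxy-2-(2-methylprop-1-en-1-yl)-3,6-bis[1-(phenylsulfonyl)indol-3-yl]-2H-benzo[b]oxete (racemic, transient) | COc1c(OC)c(-c2cn(S(=O)(=O)c3ccccc3)c3ccccc23)c4C(C=C(C)C)Oc4c1-c5cn(S(=O)(=O)c6ccccc6)c6ccccc56 | intermediate (not isolated)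
14 | (6Z)-3,4-dimethoxy-6-(3-methylbut-2-en-1-ylidene)-2,5-bis[1-(phenylsulfonyl)indol-3-yl]cyclohexa-2,4-dien-1-one | COC1=C(c2cn(S(=O)(=O)c3ccccc3)c3ccccc23)C(=O)/C(=C\C=C(C)C)C(c2cn(S(=O)(=O)c3ccccc3)c3ccccc23)=C1OC | intermediate (not isolated)
15 | 6,7-dimethoxy-2,2-dimethyl-5,8-bis[1-(phenylsulfonyl)indol-3-yl]-2H-chromene | COc1c(OC)c(-c2cn(S(=O)(=O)c3ccccc3)c3ccccc23)c2c(c1-c1cn(S(=O)(=O)c3ccccc3)c3ccccc13)OC(C)(C)C=C2 | intermediate
16 | 2-[(1Z)-3-hydroxy-3-methylbut-1-en-1-yl]-5-methoxy-3,6-bis[1-(phenylsulfonyl)indol-3-yl]-1,4-benzoquinone | COC1=C(c2cn(S(=O)(=O)c3ccccc3)c3ccccc23)C(=O)C(/C=C\C(C)(C)O)=C(c2cn(S(=O)(=O)c3ccccc3)c3ccccc23)C1=O | intermediate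
17 | 2-[(1Z)-3-hydroxy-3-methylbut-1-en-1-yl]-5-methoxy-3,6-bis[1-(phenylsulfonyl)indol-3-yl]benzene-1,4-diol | COc1c(O)c(-c2cn(S(=O)(=O)c3ccccc3)c3ccccc23)c(/C=C\C(C)(C)O)c(O)c1-c1cn(S(=O)(=O)c2ccccc2)c2ccccc12 | intermediate (not isolated)
18 | 7-methoxy-2,2-dimethyl-5,8-bis[1-(phenylsulfonyl)indol-3-yl]-2H-chromen-6-ol | COc1c(O)c(-c2cn(S(=O)(=O)c3ccccc3)c3ccccc23)c2c(c1-c1cn(S(=O)(=O)c3ccccc3)c3ccccc13)OC(C)(C)C=C2 | intermediate
19 | Kumbicin C, 5,8-di(1H-indol-3-yl)-7-methoxy-2,2-dimethyl-2H-chromen-6-ol | COc1c(O)c(-c2c[nH]c3ccccc23)c2c(c1-c1c[nH]c3ccccc13)OC(C)(C)C=C2 | target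

**Step count**

Total: 9 steps. Longest linear sequence: 9 steps (1 → 19).

**Steps most likely to fail**

1. Step 6 (aryne capture). The hindered aryne may be captured too slowly. Fluoride-triggered self-condensation of the enal, an ene reaction of the aryne with the allylic methyl groups, protonation of the aryl anion before the four-membered ring closes, or early loss of sulfonyl groups could then take over. Fallback: the fallback sets out from phenol 5 and returns at chromene 15 without an aryne. O-Alkylation of 5 with 3-chloro-3-methylbut-1-yne (DBU, catalytic CuCl2, MeCN, 0 °C) should give the aryl propargyl ether 3,3'-[2,3-dimethoxy-5-(2-methylbut-3-yn-2-yloxy)-1,4-phenylene]bis[1-(phenylsulfonyl)indole] F1. Heating F1 in xylene at 140 °C should bring about a propargyl Claisen rearrangement to the one free ortho carbon, a 1,5-hydrogen shift and oxa-6π closure, which gives 15.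

2. Step 7 (cerium oxidation). Oxidation may occur at the electron-rich C3=C4 styrene bond, or demethylation may take place at the C6/C7 ortho pair instead of the para pair. Fallback: the two methoxy groups are told apart before the pyran ring exists; the fallback sets out from phenol 5 and returns at chromenol 18. In 5 the hydroxyl is para to one methoxy group, so PhI(OAc)2 in MeCN/H2O at 0 °C should give 2-methoxy-3,6-bis[1-(phenylsulfonyl)indol-3-yl]-1,4-benzoquinone F2. Reduction with Na2S2O4 should give 3-methoxy-2,5-bis[1-(phenylsulfonyl)indol-3-yl]benzene-1,4-diol F3. Condensation of F3 with enal 11 (phenylboronic acid, AcOH, toluene, reflux with water removal) can form a chromene only at the one hydroxyl that has a free ortho carbon, and this is 18.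

3. Step 5 (retro-Brook shift). Proton transfer from an indole C2–H to the aryllithium, or attack of butyllithium at a sulfonyl group, may compete with the silyl shift. Fallback: silicon is installed before the indoles arrive; the fallback sets out from dibromophenol 3 and returns at triflate 10. Iodination of 3 with N-iodosuccinimide should give 2,5-dibromo-6-iodo-3,4-dimethoxyphenol F4, and silylation with (Me3Si)2NH should give (2,5-dibromo-6-iodo-3,4-dimethoxyphenoxy)trimethylsilane F5. Iodine-selective exchange with n-BuLi at −100 °C, retro-Brook shift and aqueous quench should give 2,5-dibromo-3,4-dimethoxy-6-(trimethylsilyl)phenol F6. Double Suzuki coupling of F6 with 4 under the conditions of step 2 should give 3,4-dimethoxy-2,5-bis[1-(phenylsulfonyl)indol-3-yl]-6-(trimethylsilyl)phenol F7, and Tf2O with pyridine in CH2Cl2 should convert F7 into 10.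

**Further compounds**

F1 | step 6 | 3,3'-[2,3-dimethoxy-5-(2-methylbut-3-yn-2-yloxy)-1,4-phenylene]bis[1-(phenylsulfonyl)indole] | COc1c(OC)c(-c2cn(S(=O)(=O)c3ccccc3)c3ccccc23)c(OC(C)(C)C#C)cc1-c1cn(S(=O)(=O)c2ccccc2)c2ccccc12
F2 | step 7 | 2-methoxy-3,6-bis[1-(phenylsulfonyl)indol-3-yl]-1,4-benzoquinone | COC1=C(c2cn(S(=O)(=O)c3ccccc3)c3ccccc23)C(=O)C=C(c2cn(S(=O)(=O)c3ccccc3)c3ccccc23)C1=O
F3 | step 7 | 3-methoxy-2,5-bis[1-(phenylsulfonyl)indol-3-yl]benzene-1,4-diol | COc1c(O)c(-c2cn(S(=O)(=O)c3ccccc3)c3ccccc23)cc(O)c1-c1cn(S(=O)(=O)c2ccccc2)c2ccccc12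
F4 | step 5 | 2,5-dibromo-6-iodo-3,4-dimethoxyphenol | COc1c(Br)c(I)c(O)c(Br)c1OC
F5 | step 5 | (2,5-dibromo-6-iodo-3,4-dimethoxyphenoxy)trimethylsilane | COc1c(Br)c(I)c(O[Si](C)(C)C)c(Br)c1OC
F6 | step 5 | 2,5-dibromo-3,4-dimethoxy-6-(trimethylsilyl)phenol | COc1c(Br)c([Si](C)(C)C)c(O)c(Br)c1OC
F7 | step 5 | 3,4-dimethoxy-2,5-bis[1-(phenylsulfonyl)indol-3-yl]-6-(trimethylsilyl)phenol | COc1c(OC)c(-c2cn(S(=O)(=O)c3ccccc3)c3ccccc23)c(O)c([Si](C)(C)C)c1-c1cn(S(=O)(=O)c2ccccc2)c2ccccc12
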